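**Retrosynthetic overview**
1. Target 21 ⇒ acyclic diene 20 by ring-closing metathesis of the C1=C10 olefin (ten-membered ring, formed last).
2. 20 ⇒ α-methylene lactone 15: silyl-to-acetate swap at C8, and the key C11–O(angelate) bond made by anodic acyloxylation of the lactone silyl ketene acetal (sets C11).
3. 15 ⇒ allyl bromide 8 + enal 13: C6–C7 bond by indium Barbier allylation, then lactonisation (γ-lactone ring, formed first; sets C6 and C7 from C8).
4. 8 ⇒ methyl (S)-glycidate (supplies C8), isopropenyl Grignard and methyl acrylate; 13 ⇒ hex-1-en-5-yne by carboalumination (sets 4E).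
5. Ring order: lactone (step 8), then carbocycle (step 11); every stereocentre traces back to the one purchased centre, C8.

Assumption: carbon labels C1–C15 follow germacrane numbering of the target (C12 = lactone carbonyl, O on C6; acetate on C8; angelate on C11), and 1, 9 and 16 are purchased.

**Step 1**
Reactants: 1 methyl (2S)-oxirane-2-carboxylate; 2 isopropenylmagnesium bromide
Product: 3 methyl (2S)-2-hydroxy-4-methylpent-4-enoate
Conditions: CuBr·SMe2 (10 mol%), THF, −40 °C
Reagents that add atoms: none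
Why: Copper-catalysed Grignard opening of the epoxide (SN2) occurs at the unsubstituted C3 faster than addition to the ester, so the purchased stereocentre (future C8) is untouched.

**Step 2**
Reactants: 3 methyl (2S)-2-hydroxy-4-methylpent-4-enoate
Product: 4 methyl (2S)-2-[(tert-butyldimethylsilyl)oxy]-4-methylpent-4-enoate
Conditions: TBSCl, imidazole, DMF, 23 °C
Reagents that add atoms: tert-butyldimethylsilyl chloride, CC(C)(C)[Si](C)(C)Cl
Why: Standard silylation gives a bulky, non-leaving ether that later steers the allyl-metal addition and cannot eliminate; no stereocentre is touched.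

**Step 3**
Reactants: 4 methyl (2S)-2-[(tert-butyldimethylsilyl)oxy]-4-methylpent-4-enoate
Product: 5 (2S)-2-[(tert-butyldimethylsilyl)oxy]-4-methylpent-4-enal
Conditions: i-Bu2AlH (1.05 equiv), CH2Cl2, −78 °C
Reagents that add atoms: none
Why: Partial ester reduction stops at the aldehyde through the stable aluminium hemiacetal, and the α-silyloxy centre is configurationally stable under these non-basic conditions.

**Step 4**
Reactants: 5 (2S)-2-[(tert-butyldimethylsilyl)oxy]-4-methylpent-4-enal; 6 methyl acrylate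
Product: 7 methyl (4S)-4-[(tert-butyldimethylsilyl)oxy]-3-hydroxy-6-methyl-2-methylidenehept-6-enoate (both C3 epimers)
Conditions: DABCO (1 equiv), MeOH (cat.), neat 6 (5 equiv), 23 °C, 4 d
Reagents that add atoms: none
Why: The Morita–Baylis–Hillman reaction forms the C7–C11 bond, and the new carbinol centre is a mixture that is erased in step 5.

**Step 5**
Reactants: 7 methyl (4S)-4-[(tert-butyldimethylsilyl)oxy]-3-hydroxy-6-methyl-2-methylidenehept-6-enoate
Product: 8 methyl (2Z,4S)-2-(bromomethyl)-4-[(tert-butyldimethylsilyl)oxy]-6-methylhepta-2,6-dienoate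
Conditions: NBS, Me2S, CH2Cl2, 0 °C
Reagents that add atoms: N-bromosuccinimide, O=C1CCC(=O)N1Br
Why: Corey–Kim-type activation of the alcohol and SN2' displacement by bromide give the conjugated allylic bromide with the thermodynamically preferred geometry (C8 cis to CH2Br), leaving C8 untouched.

**Step 6**
Reactants: 9 hex-1-en-5-yne
Product: 12 (2E)-3-methylhepta-2,6-dien-1-ol, via dimethyl alkenylalane 10 (not isolated), via lithium alkenylaluminate 11 (not isolated)
Conditions: Me3Al (2 equiv), Cp2ZrCl2 (0.2 equiv), CH2Cl2, 0 to 23 °C; n-BuLi, THF, −78 °C; (CH2O)n, −78 to 23 °C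
Reagents that add atoms: trimethylaluminium, C[Al](C)C; paraformaldehyde (formaldehyde unit), C=O
Why: Negishi zirconium-catalysed syn-carboalumination puts methyl on the internal alkyne carbon and fixes the 4E trisubstituted olefin, and the aluminate is hydroxymethylated with retention while the terminal alkene stays inert.

**Step 7**
Reactants: 12 (2E)-3-methylhepta-2,6-dien-1-ol
Product: 13 (2E)-3-methylhepta-2,6-dienal
Conditions: MnO2 (15 equiv), CH2Cl2, 23 °C
Reagents that add atoms: none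
Why: Allylic oxidation with MnO2 gives the enal without E/Z isomerisation or over-oxidation.

**Step 8**
Reactants: 8 methyl (2Z,4S)-2-(bromomethyl)-4-[(tert-butyldimethylsilyl)oxy]-6-methylhepta-2,6-dienoate; 13 (2E)-3-methylhepta-2,6-dienal
Product: 15 (4S,5S)-4-[(1S)-1-[(tert-butyldimethylsilyl)oxy]-3-methylbut-3-en-1-yl]-3-methylidene-5-[(1E)-2-methylhexa-1,5-dien-1-yl]oxolan-2-one, via syn hydroxy ester 14 (not isolated)
Conditions: indium powder (1.2 equiv), THF/H2O (1:1), 23 °C; then PPTS (10 mol%), benzene, 50 °C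
Reagents that add atoms: none
Why: In this indium Barbier allylation the 2-(methoxycarbonyl)allylindium attacks the aldehyde through its γ-carbon (C7) in a chair transition state that gives the syn adduct and hence the cis-lactone, the aldehyde approaching anti to the bulky OTBS group in the A(1,3)-minimised conformer (H8 eclipsing the alkene), so C6 and C7 are set from C8 before PPTS closes the γ-lactone.

**Step 9**
Reactants: 15 (4S,5S)-4-[(1S)-1-[(tert-butyldimethylsilyl)oxy]-3-methylbut-3-en-1-yl]-3-methylidene-5-[(1E)-2-methylhexa-1,5-dien-1-yl]oxolan-2-one; 16 angelic acid [(2Z)-2-methylbut-2-enoic acid]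
Product: 19 (3S,4S,5S)-4-[(1S)-1-[(tert-butyldimethylsilyl)oxy]-3-methylbut-3-en-1-yl]-3-methyl-5-[(1E)-2-methylhexa-1,5-dien-1-yl]-2-oxooxolan-3-yl (2Z)-2-methylbut-2-enoate, via lithium enolate 17 (not isolated), via silyl ketene acetal 18 (not isolated)
Conditions: Li(s-Bu)3BH, THF, −78 °C; TIPSOTf, −78 to 0 °C; solvent switch; then 16 (3 equiv), 2,4,6-collidine (3 equiv), n-Bu4NPF6 (0.1 M), CH2Cl2/MeCN (4:1), graphite-felt anode (+1.0 V vs Ag/AgCl), platinum cathode, undivided cell, −20 °C, 2.2 F/mol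
Reagents that add atoms: none
Why: Proposed new method: after 1,4-hydride reduction of the α-methylene lactone and O-silylation, the electron-rich silyl ketene acetal is oxidised at the anode (about +1.0 V, far below the alkenes and the angelate) to a radical cation that collidinium angelate captures at C11 on the open α face (anti to the two β side chains at C6 and C7), and a second oxidation with loss of the silyl group restores the lactone, forming the tertiary angelate and the C11 stereocentre in one operation; the closest known reaction types are the anodic α-acetoxylation of enol acetates and silyl enol ethers and the α-acyloxylation of silyl ketene acetals with PhI(OAc)2.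

**Step 10**
Reactants: 19 (3S,4S,5S)-4-[(1S)-1-[(tert-butyldimethylsilyl)oxy]-3-methylbut-3-en-1-yl]-3-methyl-5-[(1E)-2-methylhexa-1,5-dien-1-yl]-2-oxooxolan-3-yl (2Z)-2-methylbut-2-enoate
Product: 20 (3S,4R,5S)-4-[(1S)-1-(acetyloxy)-3-methylbut-3-en-1-yl]-3-methyl-5-[(1E)-2-methylhexa-1,5-dien-1-yl]-2-oxooxolan-3-yl (2Z)-2-methylbut-2-enoate
Conditions: Ac2O, Cu(OTf)2 (5 mol%), CH2Cl2, 0 °C
Reagents that add atoms: acetic anhydride, CC(=O)OC(C)=O
Why: Lewis-acid-catalysed acetolysis exchanges the silyl ether for the acetate at oxygen with retention at C8 and never frees an 8-hydroxyl that could translactonise onto C12.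

**Step 11**
Reactants: 20 (3S,4R,5S)-4-[(1S)-1-(acetyloxy)-3-methylbut-3-en-1-yl]-3-methyl-5-[(1E)-2-methylhexa-1,5-dien-1-yl]-2-oxooxolan-3-yl (2Z)-2-methylbut-2-enoate
Product: 21 (1(10)Z,4E,6S,7R,8S,11S)-8-acetoxy-11-[(2Z)-2-methylbut-2-enoyloxy]germacra-1(10),4-dien-12,6-olide (CNP0148966.1)
Conditions: second-generation Grubbs catalyst RuCl2(=CHPh)(PCy3)(H2IMes) (10 mol%), toluene (1 mM), 80 °C
Reagents that add atoms: none
Why: Ring-closing metathesis of the terminal vinyl and the 1,1-disubstituted methallyl olefin under high dilution expels ethene and closes the ten-membered ring, with the Z olefin expected because a medium ring fused to the cis-lactone and already holding the 4E olefin closes through the less strained Z-forming ruthenacyclobutane.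

**Compound list**
1 | methyl (2S)-oxirane-2-carboxylate (methyl (S)-glycidate) | COC(=O)[C@@H]1CO1 | starting material
2 | isopropenylmagnesium bromide | CC(=C)[Mg]Br | starting material
3 | methyl (2S)-2-hydroxy-4-methylpent-4-enoate | COC(=O)[C@@H](O)CC(C)=C | intermediate
4 | methyl (2S)-2-[(tert-butyldimethylsilyl)oxy]-4-methylpent-4-enoate | COC(=O)[C@@H](O[Si](C)(C)C(C)(C)C)CC(C)=C | intermediate
5 | (2S)-2-[(tert-butyldimethylsilyl)oxy]-4-methylpent-4-enal | O=C[C@@H](O[Si](C)(C)C(C)(C)C)CC(C)=C | intermediate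
6 | methyl acrylate | COC(=O)C=C | starting material
7 | methyl (4S)-4-[(tert-butyldimethylsilyl)oxy]-3-hydroxy-6-methyl-2-methylidenehept-6-enoate (both C3 epimers) | COC(=O)C(=C)C(O)[C@@H](O[Si](C)(C)C(C)(C)C)CC(C)=C | intermediate
8 | methyl (2Z,4S)-2-(bromomethyl)-4-[(tert-butyldimethylsilyl)oxy]-6-methylhepta-2,6-dienoate | COC(=O)/C(CBr)=C/[C@@H](O[Si](C)(C)C(C)(C)C)CC(C)=C | intermediate
9 | hex-1-en-5-yne | C=CCCC#C | starting material
10 | dimethyl[(1E)-2-methylhexa-1,5-dien-1-yl]alane | C[Al](C)/C=C(\C)CCC=C | intermediate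
11 | lithium butyl(dimethyl)[(1E)-2-methylhexa-1,5-dien-1-yl]aluminate | [Li+].CCCC[Al-](C)(C)/C=C(\C)CCC=C | intermediate
12 | (2E)-3-methylhepta-2,6-dien-1-ol | OC/C=C(\C)CCC=C | intermediate
13 | (2E)-3-methylhepta-2,6-dienal | O=C/C=C(\C)CCC=C | intermediate
14 | methyl (3S,4S,5E)-3-[(1S)-1-[(tert-butyldimethylsilyl)oxy]-3-methylbut-3-en-1-yl]-4-hydroxy-6-methyl-2-methylidenedeca-5,9-dienoate | COC(=O)C(=C)[C@@H]([C@@H](O)/C=C(\C)CCC=C)[C@@H](O[Si](C)(C)C(C)(C)C)CC(C)=C | intermediate
15 | (4S,5S)-4-[(1S)-1-[(tert-butyldimethylsilyl)oxy]-3-methylbut-3-en-1-yl]-3-methylidene-5-[(1E)-2-methylhexa-1,5-dien-1-yl]oxolan-2-one | C=C1C(=O)O[C@@H](/C=C(\C)CCC=C)[C@H]1[C@@H](O[Si](C)(C)C(C)(C)C)CC(C)=C | intermediate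
16 | angelic acid [(2Z)-2-methylbut-2-enoic acid] | C/C=C(/C)C(=O)O | starting material
17 | lithium (4S,5S)-4-[(1S)-1-[(tert-butyldimethylsilyl)oxy]-3-methylbut-3-en-1-yl]-3-methyl-5-[(1E)-2-methylhexa-1,5-dien-1-yl]-4,5-dihydrofuran-2-olate | [Li+].CC1=C([O-])O[C@@H](/C=C(\C)CCC=C)[C@H]1[C@@H](O[Si](C)(C)C(C)(C)C)CC(C)=C | intermediate
18 | {[(4S,5S)-4-[(1S)-1-[(tert-butyldimethylsilyl)oxy]-3-methylbut-3-en-1-yl]-3-methyl-5-[(1E)-2-methylhexa-1,5-dien-1-yl]-4,5-dihydrofuran-2-yl]oxy}tri(propan-2-yl)silane | CC1=C(O[Si](C(C)C)(C(C)C)C(C)C)O[C@@H](/C=C(\C)CCC=C)[C@H]1[C@@H](O[Si](C)(C)C(C)(C)C)CC(C)=C | intermediate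
19 | (3S,4S,5S)-4-[(1S)-1-[(tert-butyldimethylsilyl)oxy]-3-methylbut-3-en-1-yl]-3-methyl-5-[(1E)-2-methylhexa-1,5-dien-1-yl]-2-oxooxolan-3-yl (2Z)-2-methylbut-2-enoate | C/C=C(/C)C(=O)O[C@]1(C)C(=O)O[C@@H](/C=C(\C)CCC=C)[C@H]1[C@@H](O[Si](C)(C)C(C)(C)C)CC(C)=C | intermediate
20 | (3S,4R,5S)-4-[(1S)-1-(acetyloxy)-3-methylbut-3-en-1-yl]-3-methyl-5-[(1E)-2-methylhexa-1,5-dien-1-yl]-2-oxooxolan-3-yl (2Z)-2-methylbut-2-enoate | C/C=C(/C)C(=O)O[C@]1(C)C(=O)O[C@@H](/C=C(\C)CCC=C)[C@H]1[C@@H](OC(C)=O)CC(C)=C | intermediate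
21 | (3S,3aR,4S,6Z,10E,11aS)-4-(acetyloxy)-3,6,10-trimethyl-2-oxo-2,3,3a,4,5,8,9,11a-octahydrocyclodeca[b]furan-3-yl (2Z)-2-methylbut-2-enoate [(1(10)Z,4E,6S,7R,8S,11S)-8-acetoxy-11-angeloyloxygermacra-1(10),4-dien-12,6-olide] | C/C=C(/C)C(=O)O[C@]1(C)C(=O)O[C@H]2/C=C(\C)CC/C=C(/C)C[C@H](OC(C)=O)[C@H]21 | target

**Totals**
Total step count: 11 (steps 6 and 7 make fragment 13).
Longest linear sequence: 9 steps (steps 1, 2, 3, 4, 5, 8, 9, 10, 11).

**Steps most likely to fail, with fallbacks**

Step 9 (the new anodic acyloxylation). The radical cation may lose a proton instead of capturing angelate, giving a butenolide, or the ketene acetal may simply be desilylated. The fallback uses known chemistry, sets out from 15 and comes back at 19. Conjugate reduction of 15 with Li(s-Bu)3BH (THF, −78 °C, NH4Cl quench) gives the 11,13-dihydro lactone F1 as C11 epimers. Its potassium enolate (KN(SiMe3)2, THF, −78 °C) is hydroxylated with 3-phenyl-2-(phenylsulfonyl)oxaziridine on the face anti to the C7 branch, giving the 11α-hydroxy lactone F2. F2 is then acylated (Et3N, DMAP, toluene, 80 °C) with the mixed anhydride F3, made from 16 and 2,4,6-trichlorobenzoyl chloride, to give 19.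

Step 11 (ring-closing metathesis). A strained ten-membered ring with a trisubstituted olefin may close slowly, oligomerise, or give the 1(10)E isomer. The fallback sets out from 14 (isolated before lactonisation) and comes back at 21; the carbocycle is closed on the flexible open-chain adduct and the lactone is formed afterwards across the ring. Metathesis of 14 (same catalyst, 1 mM) gives the ten-membered hydroxy ester F4, and PPTS closes it to the macrocyclic α-methylene lactone F5. Li(s-Bu)3BH then TIPSOTf give its lithium enolate F6 and the triisopropylsilyl ketene acetal F7. Anodic acyloxylation with 16 as in step 9 gives the macrocyclic angelate silyl ether F8, and Ac2O/Cu(OTf)2 converts F8 into 21.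

Step 8 (syn/anti ratio and facial selectivity of the Barbier allylation). Allylindium species can equilibrate and react through open transition states. The fallback sets out from 8 and comes back at 15. Borylation of 8 (B2pin2, Pd2(dba)3 cat., toluene, 50 °C) gives the pinacol allylboronate F9. Its allylboration of 13 (toluene, 80 °C, or Sc(OTf)3 cat., 0 °C) runs through a closed six-membered transition state that transfers the fixed olefin geometry to the syn adduct 14, which PPTS lactonises to 15.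

**Further compounds**
F1 | step 9 | (4S,5S)-4-[(1S)-1-[(tert-butyldimethylsilyl)oxy]-3-methylbut-3-en-1-yl]-3-methyl-5-[(1E)-2-methylhexa-1,5-dien-1-yl]oxolan-2-one (C3 epimers) | CC1C(=O)O[C@@H](/C=C(\C)CCC=C)[C@H]1[C@@H](O[Si](C)(C)C(C)(C)C)CC(C)=C
F2 | step 9 | (3S,4S,5S)-4-[(1S)-1-[(tert-butyldimethylsilyl)oxy]-3-methylbut-3-en-1-yl]-3-hydroxy-3-methyl-5-[(1E)-2-methylhexa-1,5-dien-1-yl]oxolan-2-one | O[C@]1(C)C(=O)O[C@@H](/C=C(\C)CCC=C)[C@H]1[C@@H](O[Si](C)(C)C(C)(C)C)CC(C)=C
F3 | step 9 | (2Z)-2-methylbut-2-enoic 2,4,6-trichlorobenzoic anhydride | C/C=C(/C)C(=O)OC(=O)c1c(Cl)cc(Cl)cc1Cl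
F4 | step 11 | methyl 2-[(1S,2S,3E,7Z,10S)-10-[(tert-butyldimethylsilyl)oxy]-2-hydroxy-4,8-dimethylcyclodeca-3,7-dien-1-yl]prop-2-enoate | COC(=O)C(=C)[C@H]1[C@@H](O)/C=C(\C)CC/C=C(/C)C[C@@H]1O[Si](C)(C)C(C)(C)C
F5 | step 11 | (1(10)Z,4E,6S,7S,8S)-8-[(tert-butyldimethylsilyl)oxy]germacra-1(10),4,11(13)-trien-12,6-olide | C=C1C(=O)O[C@H]2/C=C(\C)CC/C=C(/C)C[C@H](O[Si](C)(C)C(C)(C)C)[C@H]21
F6 | step 11 | lithium C12-enolate of (1(10)Z,4E,6S,7S,8S)-8-[(tert-butyldimethylsilyl)oxy]germacra-1(10),4-dien-12,6-olide | [Li+].CC1=C([O-])O[C@H]2/C=C(\C)CC/C=C(/C)C[C@H](O[Si](C)(C)C(C)(C)C)[C@H]21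
F7 | step 11 | O-triisopropylsilyl ketene acetal of (1(10)Z,4E,6S,7S,8S)-8-[(tert-butyldimethylsilyl)oxy]germacra-1(10),4-dien-12,6-olide | CC1=C(O[Si](C(C)C)(C(C)C)C(C)C)O[C@H]2/C=C(\C)CC/C=C(/C)C[C@H](O[Si](C)(C)C(C)(C)C)[C@H]21
F8 | step 11 | (1(10)Z,4E,6S,7S,8S,11S)-8-[(tert-butyldimethylsilyl)oxy]-11-[(2Z)-2-methylbut-2-enoyloxy]germacra-1(10),4-dien-12,6-olide | C/C=C(/C)C(=O)O[C@]1(C)C(=O)O[C@H]2/C=C(\C)CC/C=C(/C)C[C@H](O[Si](C)(C)C(C)(C)C)[C@H]21
F9 | step 8 | methyl (2E,4S)-4-[(tert-butyldimethylsilyl)oxy]-6-methyl-2-[(4,4,5,5-tetramethyl-1,3,2-dioxaborolan-2-yl)methyl]hepta-2,6-dienoate | COC(=O)/C(CB1OC(C)(C)C(C)(C)O1)=C/[C@@H](O[Si](C)(C)C(C)(C)C)CC(C)=C
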